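**Retrosynthetic overview**
1. Target 16 ⇐ racemic fumarate 14 (labile lactol carbon set last by crystallisation-induced asymmetric transformation of an amine salt) ⇐ salazinic acid 13 + fumaric acid 12 (o-quinone-methide esterification).
2. Lactol 13 ⇐ depsidone 11, which carries the lactol as its methyl pseudo-ester and the CH2OH as CH2OMe (acid hydrolysis).
3. Seven-membered depsidone ring of 11 ⇐ depside 10 by direct oxidative phenol C–O coupling (ring A 2-OH onto the ring B C–H para to the ring B phenol).
4. Depside 10 ⇐ haematommic acid 3 + phthalide phenol 9 (ester bond).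
5. 9 ⇐ methyl 2,4-dihydroxy-3,6-dimethylbenzoate 4; 3 ⇐ methyl orsellinate 1. Ring order: masked lactol (phthalide) ring on ring B, then the depsidone ring, then unmasking of the lactol.

Assumption: the only stereocentre is the ring–chain-labile lactol carbon (R), so it is set in the last step and the product is kept cold and solid; the amine is defined as the enantiomer whose salt with the (R)-lactol is the less soluble one.

**Route**

Step 1
Reactants: 1 methyl 2,4-dihydroxy-6-methylbenzoate (methyl orsellinate)
Product: 2 methyl 3-formyl-2,4-dihydroxy-6-methylbenzoate (methyl haematommate)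
Conditions: Cl2CHOMe (1.3 equiv), TiCl4 (2.5 equiv), CH2Cl2, −10 → 0 °C; then 1 M HCl; minor 5-formyl isomer removed by crystallisation
Reagents that add atoms: dichloromethyl methyl ether, COC(Cl)Cl; water, O
Why: Rieche formylation, in which the titanium phenoxide chelate delivers the electrophile to C3 (ortho to both hydroxyls) and hydrolysis of the α-chloro ether gives the aldehyde.

Step 2
Reactants: 2 methyl 3-formyl-2,4-dihydroxy-6-methylbenzoate
Product: 3 3-formyl-2,4-dihydroxy-6-methylbenzoic acid (haematommic acid)
Conditions: conc. H2SO4, 0 → 20 °C, 30 min; pour onto ice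
Reagents that add atoms: water, O
Why: AAC1 (acylium) ester cleavage typical of di-ortho-substituted benzoates, run cold so that the β-resorcylic acid does not decarboxylate.

Step 3
Reactants: 4 methyl 2,4-dihydroxy-3,6-dimethylbenzoate
Product: 5 methyl 2,4-diacetoxy-3,6-dimethylbenzoate
Conditions: Ac2O (3 equiv), pyridine, DMAP (cat.), rt
Reagents that add atoms: acetic anhydride, CC(=O)OC(C)=O
Why: DMAP-catalysed O-acetylation masks both phenols so that NBS later reacts by the radical benzylic path and not by ring bromination.

Step 4
Reactants: 5 methyl 2,4-diacetoxy-3,6-dimethylbenzoate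
Product: 8 (±)-3-bromo-6-(bromomethyl)-1-oxo-1,3-dihydroisobenzofuran-5,7-diyl diacetate, via bis(bromomethyl) ester 6 (not isolated), via bromomethylphthalide diacetate 7 (not isolated)
Conditions: NBS (3.2 equiv), hν (white LED), PhCl, 130 °C, MeBr vented
Reagents that add atoms: N-bromosuccinimide, O=C1CCC(=O)N1Br
Why: Wohl–Ziegler bromination puts one bromine on each methyl, the 6-bromomethyl ester lactonises thermally with loss of MeBr, and the phthalide CH2 (benzylic and next to oxygen) takes the third bromine, while the bromomethyl group flanked by two acetoxy groups is shielded from a second bromination (as in the clean formation of hexakis(bromomethyl)benzene); the new C3 centre is racemic.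

Step 5
Reactants: 8 (±)-3-bromo-6-(bromomethyl)-1-oxo-1,3-dihydroisobenzofuran-5,7-diyl diacetate
Product: 9 (±)-5,7-dihydroxy-3-methoxy-6-(methoxymethyl)isobenzofuran-1(3H)-one
Conditions: MeOH (0.05 M), 40 °C, 6 h; concentrate below 25 °C, triturate with cold water
Reagents that add atoms: methanol, CO
Why: SN1 methanolysis of the 3-bromophthalide gives the methyl pseudo-ester, the liberated HBr catalyses transesterification of both aryl acetates, and the unmasked o-hydroxybenzyl bromide exchanges to the methyl ether through an o-quinone methide; the acetal centre is racemic.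

Step 6
Reactants: 3 haematommic acid; 9 (±)-5,7-dihydroxy-3-methoxy-6-(methoxymethyl)isobenzofuran-1(3H)-one
Product: 10 (±)-7-hydroxy-3-methoxy-6-(methoxymethyl)-1-oxo-1,3-dihydroisobenzofuran-5-yl 3-formyl-2,4-dihydroxy-6-methylbenzoate (depside)
Conditions: DCC (1.1 equiv), THF–toluene (1:1), 0 °C → rt, 16 h
Reagents that add atoms: none
Why: Carbodiimide esterification acylates the only non-chelated phenol (the 5-OH of 9; the 7-OH is hydrogen-bonded to the lactone carbonyl and the hydroxyls of 3 to CHO and CO2H), as in carbodiimide syntheses of atranorin-type depsides.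

Step 7
Reactants: 10 depside
Product: 11 (±)-8'-O-methylsalazinic acid methyl pseudo-ester (salazinic acid depsidone skeleton bearing CH2OMe in place of CH2OH and lactol OMe in place of lactol OH)
Conditions: PhI(OAc)2 (1.05 equiv, added over 1 h), (CF3)2CHOH, 2 mM, −20 → 0 °C
Reagents that add atoms: none
Why: Proposed new method: two-electron oxidation of the ring B phenol by the trivalent-iodine reagent in the ionising, non-nucleophilic fluoro-alcohol gives a phenoxenium-type species whose para carbon (the only unsubstituted ring B position) is captured intramolecularly by the ring A 2-OH through a seven-membered transition state, and loss of the para proton re-aromatises to the diaryl ether, which is the chemical counterpart of the P450 phenol coupling presumed to convert depsides into depsidones; the closest known reactions are trivalent-iodine para-oxygenation of phenols by O-nucleophiles (quinol and quinone-monoketal formation) and the MnO2 oxidative cyclisation of a chlorinated depside to a depsidone.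

Step 8
Reactants: 11 (±)-8'-O-methylsalazinic acid methyl pseudo-ester; 12 fumaric acid
Product: 14 racemic salazinic acid 8'-O-hydrogen fumarate (target constitution; lactol carbon racemic), via salazinic acid 13 (not isolated)
Conditions: TFA–H2O–1,4-dioxane (1:1:4), 60 °C; evaporate; then 12 (20 equiv), 1,4-dioxane–sulfolane (5:1), 95 °C; aqueous wash
Reagents that add atoms: water, O; fumaric acid (compound 12), OC(=O)/C=C/C(=O)O
Why: Aqueous acid hydrolyses the pseudo-ester acetal to the lactol and exchanges the o-hydroxybenzyl methyl ether for the alcohol via the o-quinone methide, and the same o-quinone methide, regenerated thermally, is captured by the large excess of fumaric acid (the known tendency of hydroxymethyl depsidones to form ethers and esters on warming in alcohols or carboxylic acids); the lactol centre is still racemic.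

Step 9
Reactants: 14 racemic salazinic acid 8'-O-hydrogen fumarate
Product: 16 salazinic acid 8'-O-hydrogen fumarate having the (R) lactol carbon (target CNP0379578.1), via dimethyl(1-phenylethyl)ammonium salt 15 (not isolated)
Conditions: PhCH(Me)NMe2 (1.0 equiv, enantiomer chosen to give 16), MeCN–EtOAc, 35 °C slurry, 48 h, then −10 °C; cold 1 M HCl–EtOAc added to the slurry at ≤ 0 °C; product isolated cold as a solid
Reagents that add atoms: none
Why: Crystallisation-induced asymmetric transformation, in which the lactol epimerises in solution through the ring-opened formyl carboxylate while the less soluble diastereomeric salt of the (R)-lactol crystallises, and cold acid then frees the acid before it can re-equilibrate.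

**Compound list**
1 | methyl 2,4-dihydroxy-6-methylbenzoate (methyl orsellinate) | COC(=O)c1c(C)cc(O)cc1O | starting material
2 | methyl 3-formyl-2,4-dihydroxy-6-methylbenzoate (methyl haematommate) | COC(=O)c1c(C)cc(O)c(C=O)c1O | intermediate
3 | 3-formyl-2,4-dihydroxy-6-methylbenzoic acid (haematommic acid) | Cc1cc(O)c(C=O)c(O)c1C(=O)O | intermediate
4 | methyl 2,4-dihydroxy-3,6-dimethylbenzoate | COC(=O)c1c(C)cc(O)c(C)c1O | starting material
5 | methyl 2,4-diacetoxy-3,6-dimethylbenzoate | COC(=O)c1c(C)cc(OC(C)=O)c(C)c1OC(C)=O | intermediate
6 | methyl 2,4-diacetoxy-3,6-bis(bromomethyl)benzoate | COC(=O)c1c(CBr)cc(OC(C)=O)c(CBr)c1OC(C)=O | intermediate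
7 | 6-(bromomethyl)-1-oxo-1,3-dihydroisobenzofuran-5,7-diyl diacetate | O=C1OCc2cc(OC(C)=O)c(CBr)c(OC(C)=O)c12 | intermediate
8 | (±)-3-bromo-6-(bromomethyl)-1-oxo-1,3-dihydroisobenzofuran-5,7-diyl diacetate | O=C1OC(Br)c2cc(OC(C)=O)c(CBr)c(OC(C)=O)c12 | intermediate
9 | (±)-5,7-dihydroxy-3-methoxy-6-(methoxymethyl)isobenzofuran-1(3H)-one | O=C1OC(OC)c2cc(O)c(COC)c(O)c12 | intermediate
10 | (±)-7-hydroxy-3-methoxy-6-(methoxymethyl)-1-oxo-1,3-dihydroisobenzofuran-5-yl 3-formyl-2,4-dihydroxy-6-methylbenzoate (depside) | Cc1cc(O)c(C=O)c(O)c1C(=O)Oc1cc2c(c(O)c1COC)C(=O)OC2OC | intermediate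
11 | (±)-8'-O-methylsalazinic acid methyl pseudo-ester (depsidone; CH2OMe and lactol OMe) | Cc1cc(O)c(C=O)c2c1C(=O)Oc1c(COC)c(O)c3c(c1O2)C(OC)OC3=O | intermediate
12 | fumaric acid | OC(=O)/C=C/C(=O)O | starting material
13 | (±)-salazinic acid | Cc1cc(O)c(C=O)c2c1C(=O)Oc1c(CO)c(O)c3c(c1O2)C(O)OC3=O | intermediate
14 | racemic salazinic acid 8'-O-hydrogen fumarate | Cc1cc(O)c(C=O)c2c1C(=O)Oc1c(COC(=O)/C=C/C(=O)O)c(O)c3c(c1O2)C(O)OC3=O | intermediate
15 | dimethyl(1-phenylethyl)ammonium salt of the (R)-lactol fumarate (one amine enantiomer, whose configuration the SMILES omits) | Cc1cc(O)c(C=O)c2c1C(=O)Oc1c(COC(=O)/C=C/C(=O)[O-])c(O)c3c(c1O2)[C@H](O)OC3=O.CC([NH+](C)C)c1ccccc1 | intermediate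
16 | salazinic acid 8'-O-hydrogen (E)-fumarate, (R) at the lactol carbon | Cc1cc(O)c(C=O)c2c1C(=O)Oc1c(COC(=O)/C=C/C(=O)O)c(O)c3c(c1O2)[C@H](O)OC3=O | target

**Step count and risks**
Total steps: 9. Longest linear sequence: 7 (steps 3, 4, 5, 6, 7, 8, 9 from compound 4).

Most likely to fail, step 7 (oxidative depside-to-depsidone coupling). The ring B phenol is electron-poor, ring A has a free position, and the product phenol is easier to oxidise than the substrate. The fallback sets out from compound 9 (using compound 3) and comes back at compound 11, replacing the oxidation by a redox-neutral coupling. NBS in MeCN at −10 °C brominates 9 at its only free ring position to give (±)-4-bromo-5,7-dihydroxy-3-methoxy-6-(methoxymethyl)isobenzofuran-1(3H)-one F1. DCC esterification of this with 3 gives (±)-4-bromo-7-hydroxy-3-methoxy-6-(methoxymethyl)-1-oxo-1,3-dihydroisobenzofuran-5-yl 3-formyl-2,4-dihydroxy-6-methylbenzoate F2. An intramolecular Ullmann etherification (CuI, N,N-dimethylglycine, K3PO4, dioxane, 90 °C) then closes the seven-membered ring to 11.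

Second, step 4 (one-pot triple bromination and lactonisation). It relies on steric discrimination between the two methyl groups. The fallback sets out from compound 2 and comes back at compound 9; the ring B side-chain carbon enters as the formyl group, so only one methyl is ever brominated. NaBH4 in THF–MeOH at 0 °C reduces 2 to methyl 2,4-dihydroxy-3-(hydroxymethyl)-6-methylbenzoate F3. Ac2O–pyridine gives methyl 2,4-diacetoxy-3-(acetoxymethyl)-6-methylbenzoate F4. NBS (2.1 equiv, hν, PhCl, 130 °C) brominates the single methyl, which lactonises and is brominated again to (±)-6-(acetoxymethyl)-3-bromo-1-oxo-1,3-dihydroisobenzofuran-5,7-diyl diacetate F5. MeOH with catalytic HCl at 40 °C converts this into 9.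

Third, step 9 (crystallisation-induced asymmetric transformation). A well-crystallising salt may not be found, or the o-hydroxybenzyl ester may suffer under the amine. The fallback sets out from compound 14 and comes back at compound 16: preparative chromatography on a polysaccharide chiral stationary phase with an acidic eluent below 0 °C, with the unwanted enantiomer re-racemised in buffered solution and recycled. It forms no new compound (none F0).

**Further compounds**
F1 | step 7 | (±)-4-bromo-5,7-dihydroxy-3-methoxy-6-(methoxymethyl)isobenzofuran-1(3H)-one | O=C1OC(OC)c2c(Br)c(O)c(COC)c(O)c12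
F2 | step 7 | (±)-4-bromo-7-hydroxy-3-methoxy-6-(methoxymethyl)-1-oxo-1,3-dihydroisobenzofuran-5-yl 3-formyl-2,4-dihydroxy-6-methylbenzoate | Cc1cc(O)c(C=O)c(O)c1C(=O)Oc1c(Br)c2c(c(O)c1COC)C(=O)OC2OC
F3 | step 4 | methyl 2,4-dihydroxy-3-(hydroxymethyl)-6-methylbenzoate | COC(=O)c1c(C)cc(O)c(CO)c1O
F4 | step 4 | methyl 2,4-diacetoxy-3-(acetoxymethyl)-6-methylbenzoate | COC(=O)c1c(C)cc(OC(C)=O)c(COC(C)=O)c1OC(C)=O
F5 | step 4 | (±)-6-(acetoxymethyl)-3-bromo-1-oxo-1,3-dihydroisobenzofuran-5,7-diyl diacetate | O=C1OC(Br)c2cc(OC(C)=O)c(COC(C)=O)c(OC(C)=O)c12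
F0 | step 9 | none | none
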